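**Retrosynthetic overview**

1. Target 22 comes from 21 by cleavage of one silyl ether. The whole bicyclic core of 21 is made in one operation from phenol 18, a 4-hydroxy-5-methyl-2-(2-oxoalkyl)benzaldehyde that already carries the complete epoxy-alkenyl side chain.
2. Enabling feature: C1 is a formyl carbon on C8a and O2 is the enol oxygen of the C3 ketone, so pyran ring B (O2–C1–C8a–C4a–C4–C3) is a cyclodehydrated 1,5-keto aldehyde. Carbocycle A (C4a–C5–C6–C7–C8–C8a) with C6=O and C7(OH)CH3 is the ortho-quinol of a para-formyl cresol, and C8–OH is a vinylogous hemiacetal (water added to the end of the O2–C1=C8a–C8 unit).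
3. Key cascade (copies azaphilone biosynthesis and dearomatises a cheap cresol aldehyde): hydroxylation at C7, ortho-quinol, closure of ring B through the O2–C1 bond, water onto C8. Ring order: oxirane (step 7), then pyran ring B (step 13); ring A is the bought arene.
4. 18 comes from benzylic C4–C3 acylation: laterally lithiated, in situ protected 2,5-dimethyl-4-silyloxybenzaldehyde 14 plus epoxy Weinreb amide 12.
5. 12 comes from Sharpless epoxidation of (2E,4E)-dienol 8, which comes from two Wittig olefinations of anti aldehyde 5, made by Fráter–Seebach methylation of ethyl (S)-3-hydroxybutanoate 1.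

Key step: step 13

Abbreviations: TBS = tert-butyldimethylsilyl, TIPS = triisopropylsilyl; ring atoms carry isochromene numbering (C1, O2, C3 … C8a).

Assumption: the sense of induction of the chiral iodyl reagent on phenol 18 cannot be read from a model; the (S)-reagent is written for the antipode that transfers oxygen to the C7 face leading to 7S, and the other antipode is used in the same way if the first run shows the opposite sense (the C7 epimers are diastereomers).

**Route**

Step 1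
Reactants: 1 ethyl (3S)-3-hydroxybutanoate
Product: 3 ethyl (2S,3S)-3-hydroxy-2-methylbutanoate, via dilithium alkoxide enolate 2 (not isolated)
Conditions: LiN(iPr)2 (2.2 equiv), THF, −50 °C; MeI, DMPU, −50 → −20 °C; aq NH4Cl
Reagents that add atoms: iodomethane, CI
Why: Fráter–Seebach alkylation; the chelated alkoxide enolate is methylated on the face anti to the C3 methyl group, so the existing C3 centre sets C2 (2S, anti).

Step 2
Reactants: 3 ethyl (2S,3S)-3-hydroxy-2-methylbutanoate
Product: 4 ethyl (2S,3S)-3-(TBS-oxy)-2-methylbutanoate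
Conditions: TBSCl, imidazole, DMF, rt
Reagents that add atoms: tert-butylchlorodimethylsilane, CC(C)(C)[Si](C)(C)Cl
Why: Standard silylation of the secondary alcohol; the ether has to last until the final step and no stereocentre is touched.

Step 3
Reactants: 4 ethyl (2S,3S)-3-(TBS-oxy)-2-methylbutanoate
Product: 5 (2S,3S)-3-(TBS-oxy)-2-methylbutanal
Conditions: iBu2AlH (1.05 equiv), CH2Cl2, −78 °C; aq potassium sodium tartrate
Reagents that add atoms: none
Why: Partial ester reduction; the tetrahedral aluminium hemiacetal is stable at −78 °C and collapses to the aldehyde only on work-up, and the α-centre should survive if the aldehyde is used at once.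

Step 4
Reactants: 5 (2S,3S)-3-(TBS-oxy)-2-methylbutanal
Product: 6 (2E,4R,5S)-5-(TBS-oxy)-2,4-dimethylhex-2-enal
Conditions: Ph3P=C(CH3)CHO, toluene, 90 °C
Reagents that add atoms: 2-(triphenyl-λ5-phosphanylidene)propanal, CC(C=O)=P(c1ccccc1)(c1ccccc1)c1ccccc1
Why: Wittig olefination with a stabilised formyl ylide gives the (E)-2-methyl enal under neutral conditions that should not epimerise C4 (the descriptor changes from S to R only through the priority change).

Step 5
Reactants: 6 (2E,4R,5S)-5-(TBS-oxy)-2,4-dimethylhex-2-enal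
Product: 7 ethyl (2E,4E,6R,7S)-7-(TBS-oxy)-2,4,6-trimethylocta-2,4-dienoate
Conditions: Ph3P=C(CH3)CO2Et, toluene, 100 °C
Reagents that add atoms: ethyl 2-(triphenyl-λ5-phosphanylidene)propanoate, CCOC(=O)C(C)=P(c1ccccc1)(c1ccccc1)c1ccccc1
Why: Second Wittig olefination with a stabilised ester ylide, E-selective on the α-branched enal, completes the (2E,4E)-diene.

Step 6
Reactants: 7 ethyl (2E,4E,6R,7S)-7-(TBS-oxy)-2,4,6-trimethylocta-2,4-dienoate
Product: 8 (2E,4E,6R,7S)-7-(TBS-oxy)-2,4,6-trimethylocta-2,4-dien-1-ol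
Conditions: iBu2AlH (2.3 equiv), CH2Cl2, −78 °C; aq potassium sodium tartrate
Reagents that add atoms: none
Why: Clean 1,2-reduction of the conjugated ester to the allylic alcohol needed for directed epoxidation.

Step 7
Reactants: 8 (2E,4E,6R,7S)-7-(TBS-oxy)-2,4,6-trimethylocta-2,4-dien-1-ol
Product: 9 [(2S,3S)-3-[(2E,4R,5S)-5-(TBS-oxy)-4-methylhex-2-en-2-yl]-2-methyloxiran-2-yl]methanol
Conditions: Ti(OiPr)4 (0.1 equiv), L-(+)-diethyl tartrate (0.12 equiv), t-BuOOH (in decane), 4 Å molecular sieves, CH2Cl2, −25 °C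
Reagents that add atoms: tert-butyl hydroperoxide, CC(C)(C)OO
Why: Sharpless asymmetric epoxidation; the titanium-bound hydroxyl directs oxygen only to the 2,3-alkene, L-(+)-tartrate sets both oxirane centres as (2S,3S) by reagent control, and the E geometry places the alkenyl and CH2OH groups trans.

Step 8
Reactants: 9 [(2S,3S)-3-[(2E,4R,5S)-5-(TBS-oxy)-4-methylhex-2-en-2-yl]-2-methyloxiran-2-yl]methanol
Product: 11 (2R,3S)-3-[(2E,4R,5S)-5-(TBS-oxy)-4-methylhex-2-en-2-yl]-2-methyloxirane-2-carboxylic acid, via epoxy aldehyde 10 (not isolated)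
Conditions: TEMPO (0.2 equiv), PhI(OAc)2 (2.2 equiv), MeCN/H2O, Na2HPO4/NaH2PO4 buffer (pH 7), 0 °C → rt
Reagents that add atoms: water, O
Why: Oxoammonium oxidation of the primary alcohol to the aldehyde and of its hydrate to the acid under buffered conditions that spare alkene, oxirane and silyl ether; the α-carbon is quaternary and cannot epimerise.

Step 9
Reactants: 11 (2R,3S)-3-[(2E,4R,5S)-5-(TBS-oxy)-4-methylhex-2-en-2-yl]-2-methyloxirane-2-carboxylic acid
Product: 12 (2R,3S)-3-[(2E,4R,5S)-5-(TBS-oxy)-4-methylhex-2-en-2-yl]-N-methoxy-N,2-dimethyloxirane-2-carboxamide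
Conditions: MeNH(OMe)·HCl, EDC·HCl, HOBt (cat.), iPr2NEt, CH2Cl2, 0 °C → rt
Reagents that add atoms: N,O-dimethylhydroxylamine hydrochloride, CNOC.Cl
Why: Carbodiimide amidation of the freshly made glycidic acid gives the Weinreb amide, an acyl donor that takes up one carbanion only.

Step 10
Reactants: 13 4-hydroxy-2,5-dimethylbenzaldehyde
Product: 14 2,5-dimethyl-4-(TIPS-oxy)benzaldehyde
Conditions: iPr3SiCl, imidazole, DMF, rt
Reagents that add atoms: chlorotriisopropylsilane, CC(C)[Si](Cl)(C(C)C)C(C)C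
Why: Silylation masks the acidic phenol so that the benzylic position can be lithiated.

Step 11
Reactants: 14 2,5-dimethyl-4-(TIPS-oxy)benzaldehyde; 12 (2R,3S)-3-[(2E,4R,5S)-5-(TBS-oxy)-4-methylhex-2-en-2-yl]-N-methoxy-N,2-dimethyloxirane-2-carboxamide
Product: 17 2-{2-[(2R,3S)-3-[(2E,4R,5S)-5-(TBS-oxy)-4-methylhex-2-en-2-yl]-2-methyloxiran-2-yl]-2-oxoethyl}-5-methyl-4-(TIPS-oxy)benzaldehyde, via lithium α-amino alkoxide 15 (not isolated), via benzylic lithium compound 16 (not isolated)
Conditions: MeNHCH2CH2NMe2, n-BuLi, THF, −20 °C; n-BuLi (1.1 equiv), −20 °C; 12, −78 → −20 °C; aq NH4Cl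
Reagents that add atoms: none
Why: In situ protection of the aldehyde as a lithium α-amino alkoxide directs deprotonation to the neighbouring ortho methyl group (directed lateral lithiation, known for ortho-tolualdehydes), and the benzylic lithium compound is acylated once by the Weinreb amide through its chelated tetrahedral adduct, so work-up releases the C3 ketone and the C1 aldehyde together; no stereocentre is affected because the carbon next to the new ketone is quaternary.

Step 12
Reactants: 17 2-{2-[(2R,3S)-3-[(2E,4R,5S)-5-(TBS-oxy)-4-methylhex-2-en-2-yl]-2-methyloxiran-2-yl]-2-oxoethyl}-5-methyl-4-(TIPS-oxy)benzaldehyde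
Product: 18 4-hydroxy-5-methyl-2-{2-[(2R,3S)-3-[(2E,4R,5S)-5-(TBS-oxy)-4-methylhex-2-en-2-yl]-2-methyloxiran-2-yl]-2-oxoethyl}benzaldehyde
Conditions: Bu4NF (1.1 equiv), AcOH (1.1 equiv), THF, 0 °C
Reagents that add atoms: none
Why: Buffered fluoride cleaves the aryl silyl ether (phenoxide leaving group, activated by the para formyl group) much faster than the hindered secondary alkyl silyl ether, and the weakly acidic medium leaves the oxirane and the keto aldehyde alone.

Step 13
Reactants: 18 4-hydroxy-5-methyl-2-{2-[(2R,3S)-3-[(2E,4R,5S)-5-(TBS-oxy)-4-methylhex-2-en-2-yl]-2-methyloxiran-2-yl]-2-oxoethyl}benzaldehyde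
Product: 21 (7S,8R)-3-[(2R,3S)-3-[(2E,4R,5S)-5-(TBS-oxy)-4-methylhex-2-en-2-yl]-2-methyloxiran-2-yl]-7,8-dihydroxy-7-methyl-7,8-dihydro-6H-isochromen-6-one, via ortho-quinol dienone 19 (not isolated), via bicyclic oxocarbenium ion 20 (not isolated)
Conditions: (S)-4-tert-butyl-2-(2-iodylphenyl)-4,5-dihydro-1,3-oxazole (1.1 equiv), THF, −30 → 0 °C; then THF/H2O, Na2HPO4/NaH2PO4 buffer (pH 7), 0 °C → rt
Reagents that add atoms: (S)-4-tert-butyl-2-(2-iodylphenyl)-4,5-dihydro-1,3-oxazole, CC(C)(C)[C@H]1COC(=N1)c1ccccc1I(=O)=O; water, O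
Why: Proposed new method: the phenol exchanges onto the pentavalent iodine centre and oxygen is transferred intramolecularly to the methyl-bearing ortho carbon C7 (hydroxylative phenol dearomatisation, the known reaction type for 2-alkylphenols), giving ortho-quinol 19, in which the C3 ketone enolises towards C4 and its enol oxygen adds to the now non-aromatic, highly electrophilic C1 formyl group; this 6-exo-trig closure of pyran ring B through the O2–C1 bond followed by loss of water is the known ring closure of hydroxylated 2-(2-oxoalkyl)benzaldehydes in azaphilone biosynthesis and its chemical copies, and here it leads to the cross-conjugated oxocarbenium ion 20. The new element is the capture of 20 by water at C8 (a 1,6-type conjugate hydration whose closest known counterpart is the addition of water to quinone methides and vinylogous oxocarbenium ions), which turns O2–C1=C8a into the enol ether and C8 into the vinylogous hemiacetal carbon of the target. C7 (S) is set by the chiral reagent, since the oxygen is delivered inside the chiral aryl-iodine phenolate complex, and C8 (R) by the substrate: water should add anti to the electronegative and bulky C7 oxygen substituent (free or still bound to trivalent iodine), giving the 7,8-trans diol. The step needs oxygenation at C7 and not at the free ortho carbon C5 (C7 is the more electron-rich, alkylated position and C5 is shielded by the C4a side chain), reaction at the phenol and not at the alkene, oxirane, silyl ether or new C8 carbinol (the reagent engages only through the phenolic OH and is used as one equivalent at low temperature), and water capture at C8 and not at C1 (C1 capture gives a lactol that reverts to 20). Because C8–OH is a vinylogous hemiacetal, a cis epimer can be returned to the equilibrium in wet buffered solvent.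

Step 14
Reactants: 21 (7S,8R)-3-[(2R,3S)-3-[(2E,4R,5S)-5-(TBS-oxy)-4-methylhex-2-en-2-yl]-2-methyloxiran-2-yl]-7,8-dihydroxy-7-methyl-7,8-dihydro-6H-isochromen-6-one
Product: 22 pestaphilone D, (7S,8R)-7,8-dihydroxy-3-[(2R,3S)-3-[(2E,4R,5S)-5-hydroxy-4-methylhex-2-en-2-yl]-2-methyloxiran-2-yl]-7-methyl-7,8-dihydro-6H-isochromen-6-one
Conditions: HF·pyridine, pyridine, THF, 0 °C → rt
Reagents that add atoms: none
Why: Fluoride cleavage of the secondary silyl ether with pyridine-buffered HF·pyridine should be mild enough to leave the vinyl oxirane and the C8 vinylogous hemiacetal intact, and it touches no stereocentre.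

**Compound list**

1 | ethyl (3S)-3-hydroxybutanoate | CCOC(=O)C[C@H](C)O | starting material
2 | dilithium alkoxide enolate of 1 | CCOC(O[Li])=C[C@H](C)O[Li] | intermediate
3 | ethyl (2S,3S)-3-hydroxy-2-methylbutanoate | CCOC(=O)[C@@H](C)[C@H](C)O | intermediate
4 | ethyl (2S,3S)-3-[(tert-butyldimethylsilyl)oxy]-2-methylbutanoate | CCOC(=O)[C@@H](C)[C@H](C)O[Si](C)(C)C(C)(C)C | intermediate
5 | (2S,3S)-3-[(tert-butyldimethylsilyl)oxy]-2-methylbutanal | O=C[C@@H](C)[C@H](C)O[Si](C)(C)C(C)(C)C | intermediate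
6 | (2E,4R,5S)-5-[(tert-butyldimethylsilyl)oxy]-2,4-dimethylhex-2-enal | C/C(=C\[C@@H](C)[C@H](C)O[Si](C)(C)C(C)(C)C)C=O | intermediate
7 | ethyl (2E,4E,6R,7S)-7-[(tert-butyldimethylsilyl)oxy]-2,4,6-trimethylocta-2,4-dienoate | CCOC(=O)/C(C)=C/C(C)=C/[C@@H](C)[C@H](C)O[Si](C)(C)C(C)(C)C | intermediate
8 | (2E,4E,6R,7S)-7-[(tert-butyldimethylsilyl)oxy]-2,4,6-trimethylocta-2,4-dien-1-ol | OC/C(C)=C/C(C)=C/[C@@H](C)[C@H](C)O[Si](C)(C)C(C)(C)C | intermediate
9 | [(2S,3S)-3-[(2E,4R,5S)-5-[(tert-butyldimethylsilyl)oxy]-4-methylhex-2-en-2-yl]-2-methyloxiran-2-yl]methanol | C/C(=C\[C@@H](C)[C@H](C)O[Si](C)(C)C(C)(C)C)[C@@H]1O[C@@]1(C)CO | intermediate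
10 | (2R,3S)-3-[(2E,4R,5S)-5-[(tert-butyldimethylsilyl)oxy]-4-methylhex-2-en-2-yl]-2-methyloxirane-2-carbaldehyde | C/C(=C\[C@@H](C)[C@H](C)O[Si](C)(C)C(C)(C)C)[C@@H]1O[C@@]1(C)C=O | intermediate
11 | (2R,3S)-3-[(2E,4R,5S)-5-[(tert-butyldimethylsilyl)oxy]-4-methylhex-2-en-2-yl]-2-methyloxirane-2-carboxylic acid | C/C(=C\[C@@H](C)[C@H](C)O[Si](C)(C)C(C)(C)C)[C@@H]1O[C@@]1(C)C(=O)O | intermediate
12 | (2R,3S)-3-[(2E,4R,5S)-5-[(tert-butyldimethylsilyl)oxy]-4-methylhex-2-en-2-yl]-N-methoxy-N,2-dimethyloxirane-2-carboxamide | C/C(=C\[C@@H](C)[C@H](C)O[Si](C)(C)C(C)(C)C)[C@@H]1O[C@@]1(C)C(=O)N(C)OC | intermediate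
13 | 4-hydroxy-2,5-dimethylbenzaldehyde | Cc1cc(O)c(C)cc1C=O | starting material
14 | 2,5-dimethyl-4-[(triisopropylsilyl)oxy]benzaldehyde | Cc1cc(O[Si](C(C)C)(C(C)C)C(C)C)c(C)cc1C=O | intermediate
15 | lithium {[2-(dimethylamino)ethyl](methyl)amino}{2,5-dimethyl-4-[(triisopropylsilyl)oxy]phenyl}methanolate | [Li]OC(N(C)CCN(C)C)c1cc(C)c(O[Si](C(C)C)(C(C)C)C(C)C)cc1C | intermediate
16 | 2-(lithiomethyl) derivative of 15 (benzylic lithium compound) | [Li]Cc1cc(O[Si](C(C)C)(C(C)C)C(C)C)c(C)cc1C(O[Li])N(C)CCN(C)C | intermediate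
17 | 2-{2-[(2R,3S)-3-[(2E,4R,5S)-5-[(tert-butyldimethylsilyl)oxy]-4-methylhex-2-en-2-yl]-2-methyloxiran-2-yl]-2-oxoethyl}-5-methyl-4-[(triisopropylsilyl)oxy]benzaldehyde | C/C(=C\[C@@H](C)[C@H](C)O[Si](C)(C)C(C)(C)C)[C@@H]1O[C@@]1(C)C(=O)Cc1cc(O[Si](C(C)C)(C(C)C)C(C)C)c(C)cc1C=O | intermediate
18 | 4-hydroxy-5-methyl-2-{2-[(2R,3S)-3-[(2E,4R,5S)-5-[(tert-butyldimethylsilyl)oxy]-4-methylhex-2-en-2-yl]-2-methyloxiran-2-yl]-2-oxoethyl}benzaldehyde | C/C(=C\[C@@H](C)[C@H](C)O[Si](C)(C)C(C)(C)C)[C@@H]1O[C@@]1(C)C(=O)Cc1cc(O)c(C)cc1C=O | intermediate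
19 | (3S)-3-hydroxy-3-methyl-4-oxo-6-{2-[(2R,3S)-3-[(2E,4R,5S)-5-[(tert-butyldimethylsilyl)oxy]-4-methylhex-2-en-2-yl]-2-methyloxiran-2-yl]-2-oxoethyl}cyclohexa-1,5-diene-1-carbaldehyde (ortho-quinol) | C/C(=C\[C@@H](C)[C@H](C)O[Si](C)(C)C(C)(C)C)[C@@H]1O[C@@]1(C)C(=O)CC1=CC(=O)[C@@](C)(O)C=C1C=O | intermediate
20 | (7S)-3-[(2R,3S)-3-[(2E,4R,5S)-5-[(tert-butyldimethylsilyl)oxy]-4-methylhex-2-en-2-yl]-2-methyloxiran-2-yl]-7-hydroxy-7-methyl-6-oxo-6,7-dihydroisochromen-2-ium (oxocarbenium ion) | C/C(=C\[C@@H](C)[C@H](C)O[Si](C)(C)C(C)(C)C)[C@@H]1O[C@@]1(C)C1=CC2=CC(=O)[C@@](C)(O)C=C2C=[O+]1 | intermediate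
21 | (7S,8R)-3-[(2R,3S)-3-[(2E,4R,5S)-5-[(tert-butyldimethylsilyl)oxy]-4-methylhex-2-en-2-yl]-2-methyloxiran-2-yl]-7,8-dihydroxy-7-methyl-7,8-dihydro-6H-isochromen-6-one | C/C(=C\[C@@H](C)[C@H](C)O[Si](C)(C)C(C)(C)C)[C@@H]1O[C@@]1(C)C1=CC2=CC(=O)[C@@](C)(O)[C@H](O)C2=CO1 | intermediate
22 | pestaphilone D, (7S,8R)-7,8-dihydroxy-3-[(2R,3S)-3-[(2E,4R,5S)-5-hydroxy-4-methylhex-2-en-2-yl]-2-methyloxiran-2-yl]-7-methyl-7,8-dihydro-6H-isochromen-6-one | C/C(=C\[C@@H](C)[C@H](C)O)[C@@H]1O[C@@]1(C)C1=CC2=CC(=O)[C@@](C)(O)[C@H](O)C2=CO1 | target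

**Step count and risks**

Total steps: 14. Longest linear sequence: 13 steps (from 1 through steps 1–9 and 11–14 to 22).

Steps most likely to fail:

1. Step 13 (proposed method). What may go wrong: slow ligand exchange and oxygen transfer on the para-formyl phenol, oxygenation at the unsubstituted ortho carbon C5, poor facial selectivity at C7 or in the water addition at C8, and over-oxidation of the new C8 carbinol.
Fallback, known reaction types only; it sets out from 12 and comes back to the route at 21. Commercial 2,4-dihydroxy-3,6-dimethylbenzaldehyde F1 is silylated (TBSOTf, 2,6-lutidine) to its bis(tert-butyldimethylsilyl) ether F2. As in step 11, in situ protection gives lithium α-amino alkoxide F3, lateral lithiation gives benzylic lithium compound F4, and acylation with 12 gives keto aldehyde F5. Buffered Bu4NF removes the two aryl silyl groups to give resorcinol keto aldehyde F6. The enantioselective hydroxylative dearomatisation known for 2,4-dihydroxy-3-methyl-6-(2-oxoalkyl)benzaldehydes (flavin-dependent monooxygenase picked from a panel for the C7 configuration drawn, NADPH recycling, aqueous buffer) should give the C7-hydroxylated ortho-quinol F7, which closes ring B through the same O2–C1 bond to the 6,8-dione F8 (named 7R because the priorities change; same spatial arrangement at C7 as in 21). Hydroxyl-directed reduction of the C8 ketone (Me4NBH(OAc)3, MeCN/AcOH, −30 °C; hydride delivered from the face of the C7 hydroxyl, hence the trans diol) should then give 21. Discrimination between the C8 and C6 carbonyl groups in this reduction is not secured by precedent.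

2. Step 11. What may go wrong: ring (ortho) lithiation or incomplete benzylic lithiation, attack of residual butyllithium on the amide, and slow acylation at the hindered carbonyl group.
Fallback; it sets out from 14 and comes back at 17. Condensation of 14 with tert-butylamine (MgSO4, CH2Cl2) gives N-tert-butyl aldimine F9. LiN(iPr)2 in THF (−78 → 0 °C) gives the resonance-stabilised lithiated imine F10, which is acylated by 12 to keto imine F11. Hydrolysis of the hindered imine with aqueous AcOH/NaOAc buffer should give 17.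

3. Step 14. What may go wrong: opening of the vinyl oxirane or ionisation and substitution at C8 during desilylation of the finished core, or incomplete cleavage of the hindered silyl ether.
Fallback; it sets out from 17 and comes back at 22. Both silyl ethers are removed at the robust aromatic stage (Bu4NF/AcOH, THF, rt) to give dihydroxy keto aldehyde F12. The conditions of step 13 (1.05 equiv of reagent at low temperature, the phenol reacting much faster than the isolated secondary alcohol) should then convert F12 through ortho-quinol F13 and oxocarbenium ion F14 directly into 22, so that the dearomatisation becomes the last step.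

**Further compounds**

F1 | step 13 | 2,4-dihydroxy-3,6-dimethylbenzaldehyde | Cc1cc(O)c(C)c(O)c1C=O
F2 | step 13 | 2,4-bis[(tert-butyldimethylsilyl)oxy]-3,6-dimethylbenzaldehyde | Cc1cc(O[Si](C)(C)C(C)(C)C)c(C)c(O[Si](C)(C)C(C)(C)C)c1C=O
F3 | step 13 | lithium {2,4-bis[(tert-butyldimethylsilyl)oxy]-3,6-dimethylphenyl}{[2-(dimethylamino)ethyl](methyl)amino}methanolate | [Li]OC(N(C)CCN(C)C)c1c(C)cc(O[Si](C)(C)C(C)(C)C)c(C)c1O[Si](C)(C)C(C)(C)C
F4 | step 13 | 6-(lithiomethyl) derivative of F3 (benzylic lithium compound) | [Li]Cc1cc(O[Si](C)(C)C(C)(C)C)c(C)c(O[Si](C)(C)C(C)(C)C)c1C(O[Li])N(C)CCN(C)C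
F5 | step 13 | 2,4-bis[(tert-butyldimethylsilyl)oxy]-3-methyl-6-{2-[(2R,3S)-3-[(2E,4R,5S)-5-[(tert-butyldimethylsilyl)oxy]-4-methylhex-2-en-2-yl]-2-methyloxiran-2-yl]-2-oxoethyl}benzaldehyde | C/C(=C\[C@@H](C)[C@H](C)O[Si](C)(C)C(C)(C)C)[C@@H]1O[C@@]1(C)C(=O)Cc1cc(O[Si](C)(C)C(C)(C)C)c(C)c(O[Si](C)(C)C(C)(C)C)c1C=O
F6 | step 13 | 2,4-dihydroxy-3-methyl-6-{2-[(2R,3S)-3-[(2E,4R,5S)-5-[(tert-butyldimethylsilyl)oxy]-4-methylhex-2-en-2-yl]-2-methyloxiran-2-yl]-2-oxoethyl}benzaldehyde | C/C(=C\[C@@H](C)[C@H](C)O[Si](C)(C)C(C)(C)C)[C@@H]1O[C@@]1(C)C(=O)Cc1cc(O)c(C)c(O)c1C=O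
F7 | step 13 | C7-hydroxylated ortho-quinol of F6 (2,3-dihydroxy-3-methyl-4-oxocyclohexa-1,5-diene-1-carbaldehyde core) | C/C(=C\[C@@H](C)[C@H](C)O[Si](C)(C)C(C)(C)C)[C@@H]1O[C@@]1(C)C(=O)CC1=CC(=O)[C@@](C)(O)C(O)=C1C=O
F8 | step 13 | (7R)-3-[(2R,3S)-3-[(2E,4R,5S)-5-[(tert-butyldimethylsilyl)oxy]-4-methylhex-2-en-2-yl]-2-methyloxiran-2-yl]-7-hydroxy-7-methyl-6H-isochromene-6,8(7H)-dione | C/C(=C\[C@@H](C)[C@H](C)O[Si](C)(C)C(C)(C)C)[C@@H]1O[C@@]1(C)C1=CC2=CC(=O)[C@@](C)(O)C(=O)C2=CO1
F9 | step 11 | (E)-N-tert-butyl-1-{2,5-dimethyl-4-[(triisopropylsilyl)oxy]phenyl}methanimine | CC(C)(C)/N=C/c1cc(C)c(O[Si](C(C)C)(C(C)C)C(C)C)cc1C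
F10 | step 11 | 2-(lithiomethyl) derivative of F9 (lithiated imine) | [Li]Cc1cc(O[Si](C(C)C)(C(C)C)C(C)C)c(C)cc1/C=N/C(C)(C)C
F11 | step 11 | N-tert-butyl imine of 17 (keto imine) | C/C(=C\[C@@H](C)[C@H](C)O[Si](C)(C)C(C)(C)C)[C@@H]1O[C@@]1(C)C(=O)Cc1cc(O[Si](C(C)C)(C(C)C)C(C)C)c(C)cc1/C=N/C(C)(C)C
F12 | step 14 | 4-hydroxy-2-{2-[(2R,3S)-3-[(2E,4R,5S)-5-hydroxy-4-methylhex-2-en-2-yl]-2-methyloxiran-2-yl]-2-oxoethyl}-5-methylbenzaldehyde | C/C(=C\[C@@H](C)[C@H](C)O)[C@@H]1O[C@@]1(C)C(=O)Cc1cc(O)c(C)cc1C=O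
F13 | step 14 | (3S)-3-hydroxy-6-{2-[(2R,3S)-3-[(2E,4R,5S)-5-hydroxy-4-methylhex-2-en-2-yl]-2-methyloxiran-2-yl]-2-oxoethyl}-3-methyl-4-oxocyclohexa-1,5-diene-1-carbaldehyde (ortho-quinol) | C/C(=C\[C@@H](C)[C@H](C)O)[C@@H]1O[C@@]1(C)C(=O)CC1=CC(=O)[C@@](C)(O)C=C1C=O
F14 | step 14 | (7S)-7-hydroxy-3-[(2R,3S)-3-[(2E,4R,5S)-5-hydroxy-4-methylhex-2-en-2-yl]-2-methyloxiran-2-yl]-7-methyl-6-oxo-6,7-dihydroisochromen-2-ium (oxocarbenium ion) | C/C(=C\[C@@H](C)[C@H](C)O)[C@@H]1O[C@@]1(C)C1=CC2=CC(=O)[C@@](C)(O)C=C2C=[O+]1
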